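**Retrosynthetic overview**

1. Feature: in the ten-membered carbocycle, C7 carries the 1-carboxyvinyl unit (C11=C13, C12) next to the oxygenated C8. This homoallylic alcohol O–C8–C7–C11=C13 is the retron of a [2,3]-Wittig shift and also the open form of the C6–O–C12 α-methylene-γ-lactone.
2. Late stage: the lactone ring (O6 to C12), the C8 and C9 esters and the C14 aldehyde are made from a ten-membered 8-hydroxy-9-ketone that carries the C7 acrylate.
3. Key disconnection: C7–C8, formed by [2,3]-shift of the C8 lithium enolate of a 13-membered α-(allyloxy) enone across its C8–O–C13 ether (ring contraction 13 to 10).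
4. The 13-membered ether is opened at C9–C10 (Nozaki–Hiyama–Kishi closure). Its chain comes from (S)-glyceraldehyde acetonide (C5–C7) by two Wittig olefinations (C4=C5, C1=C10) and a Morita–Baylis–Hillman/SN2′ sequence (C7=C11, C13–O).
5. Ring order: 13-membered oxacycle, then ten-membered carbocycle, then γ-lactone.

Key step: step 19

Remark (assumption): germacrane numbering (C1–C15) is used for all intermediates; TES = triethylsilyl, TBS = tert-butyldimethylsilyl, TBDPS = tert-butyldiphenylsilyl, DMP = Dess–Martin periodinane; the Morita–Baylis–Hillman carbinol (C7) and the Nozaki–Hiyama–Kishi carbinol (C9) are carried on as epimer mixtures because both centres are removed again; the C8 carbinol from the rearrangement is assigned 8α (trans to the C7 acrylate) on the transition-state argument of step 19, so the C8 ester is introduced with inversion.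

**Route**

Step 1
Reactants: 1 ethyl (triphenylphosphoranylidene)acetate; 2 allyl bromide
Product: 4 ethyl 2-(triphenylphosphoranylidene)pent-4-enoate, via phosphonium bromide 3 (not isolated)
Conditions: EtOAc, reflux; then NaOH (aq), CH2Cl2, 0 °C
Reagents that add atoms: none
Why: C-alkylation of a stabilised ylide by an allylic bromide and deprotonation of the resulting salt is the standard way to an α-substituted stabilised Wittig reagent; no stereocentre is formed.

Step 2
Reactants: 4 ethyl 2-(triphenylphosphoranylidene)pent-4-enoate; 5 (S)-2,2-dimethyl-1,3-dioxolane-4-carbaldehyde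
Product: 6 ethyl (2E)-2-{[(4R)-2,2-dimethyl-1,3-dioxolan-4-yl]methylidene}pent-4-enoate
Conditions: CH2Cl2, rt
Reagents that add atoms: none
Why: Wittig olefination with an α-substituted stabilised ylide is E-selective (ester trans to C6), which sets C4=C5 with C15 trans to C6, and the neutral conditions should leave the C6 stereocentre of the α-alkoxy aldehyde untouched.

Step 3
Reactants: 6 the dienoate from step 2
Product: 7 (2E)-2-{[(4R)-2,2-dimethyl-1,3-dioxolan-4-yl]methylidene}pent-4-en-1-ol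
Conditions: iBu2AlH, CH2Cl2, −78 °C; KNaC4H4O6 (aq)
Reagents that add atoms: none
Why: iBu2AlH reduction of the conjugated ester gives the allylic alcohol (C15) by 1,2-reduction and spares the acetonide and both alkenes.

Step 4
Reactants: 7 the C15 allylic alcohol
Product: 8 C15 TBDPS ether of 7
Conditions: TBDPSCl, imidazole, DMF, rt
Reagents that add atoms: tert-butyl(chloro)diphenylsilane, CC(C)(C)[Si](Cl)(c1ccccc1)c1ccccc1
Why: silyl ether formation at the primary alcohol with the acid-stable group that has to outlast all other protecting groups.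

Step 5
Reactants: 8 the acetonide
Product: 9 (2R,3E)-4-{[tert-butyl(diphenyl)silyl]oxymethyl}hepta-3,6-diene-1,2-diol (C6/C7 diol)
Conditions: AcOH–H2O (4:1), 40 °C
Reagents that add atoms: none
Why: acid-catalysed acetal hydrolysis of the terminal acetonide; the TBDPS ether is stable to aqueous acetic acid.

Step 6
Reactants: 9 the C6/C7 diol
Product: 10 (2R,3E)-4-{[tert-butyl(diphenyl)silyl]oxymethyl}-1,2-bis(triethylsilyloxy)hepta-3,6-diene
Conditions: TESCl, imidazole, DMAP (cat.), DMF, 0 °C → rt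
Reagents that add atoms: chlorotriethylsilane, CC[Si](Cl)(CC)CC
Why: exhaustive silylation of the diol; the primary (C7) and secondary (C6) TES ethers are told apart later by the Swern conditions of step 12.

Step 7
Reactants: 10 the bis-TES diene
Product: 12 (4E,6R)-4-{[tert-butyl(diphenyl)silyl]oxymethyl}-6,7-bis(triethylsilyloxy)hept-4-en-1-ol (C1 alcohol), via alkylborane 11 (not isolated)
Conditions: 9-BBN, THF, 0 °C → rt; then NaOH (aq), H2O2, 0 °C
Reagents that add atoms: hydrogen peroxide, OO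
Why: hydroboration–oxidation; 9-BBN adds anti-Markovnikov and only to the monosubstituted alkene, so the trisubstituted C4=C5 alkene is left, and silyl ethers survive the basic peroxide work-up.

Step 8
Reactants: 12 the C1 alcohol
Product: 13 (4E,6R)-4-{[tert-butyl(diphenyl)silyl]oxymethyl}-6,7-bis(triethylsilyloxy)hept-4-enal (C1 aldehyde)
Conditions: DMP, NaHCO3, CH2Cl2, 0 °C → rt
Reagents that add atoms: none
Why: Dess–Martin oxidation of a primary alcohol to the aldehyde under buffered conditions that spare the silyl ethers.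

Step 9
Reactants: 13 the C1 aldehyde; 1 ethyl (triphenylphosphoranylidene)acetate
Product: 15 ethyl (2Z,6E,8R)-6-{[tert-butyl(diphenyl)silyl]oxymethyl}-2-iodo-8,9-bis(triethylsilyloxy)nona-2,6-dienoate, via iodo ylide 14 (not isolated)
Conditions: 1, N-iodosuccinimide, CH2Cl2, −20 °C; then 13, rt
Reagents that add atoms: N-iodosuccinimide, O=C1CCC(=O)N1I
Why: iodination of the stabilised ylide in the flask and Wittig olefination should give the (Z)-α-iodoenoate (ester trans to C2, iodine cis to C2), so that C14 ends trans to C2 and the iodine marks the position of C9.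

Step 10
Reactants: 15 the iodoenoate
Product: 16 (2Z,6E,8R)-6-{[tert-butyl(diphenyl)silyl]oxymethyl}-2-iodo-8,9-bis(triethylsilyloxy)nona-2,6-dien-1-ol (C14 alcohol)
Conditions: iBu2AlH, CH2Cl2, −78 °C; KNaC4H4O6 (aq)
Reagents that add atoms: none
Why: iBu2AlH reduction of the ester to the allylic alcohol; alkenyl iodides are inert to this reagent at −78 °C.

Step 11
Reactants: 16 the C14 alcohol
Product: 17 C14 TBS ether of 16
Conditions: TBSCl, imidazole, DMF, rt
Reagents that add atoms: tert-butyl(chloro)dimethylsilane, CC(C)(C)[Si](C)(C)Cl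
Why: silyl ether formation; TBS is chosen so that C14 can be unmasked before the C15 TBDPS ether.

Step 12
Reactants: 17 the fully silylated iodide
Product: 18 (2R,3E,7Z)-9-{[tert-butyl(dimethyl)silyl]oxy}-4-{[tert-butyl(diphenyl)silyl]oxymethyl}-8-iodo-2-(triethylsilyloxy)nona-3,7-dienal (C7 aldehyde)
Conditions: (COCl)2, DMSO, CH2Cl2, −78 → −30 °C; Et3N, −78 → 0 °C
Reagents that add atoms: none
Why: under Swern conditions a primary TES ether is cleaved by the chlorosulfonium salt and oxidised directly to the aldehyde while secondary TES, TBS and TBDPS ethers persist; the amine is added cold to limit epimerisation at C6.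

Step 13
Reactants: 18 the C7 aldehyde; 19 methyl acrylate
Product: 20 methyl (4R,5E,9Z)-11-{[tert-butyl(dimethyl)silyl]oxy}-6-{[tert-butyl(diphenyl)silyl]oxymethyl}-3-hydroxy-10-iodo-2-methylidene-4-(triethylsilyloxy)undeca-5,9-dienoate (C7 carbinol, both epimers)
Conditions: 19 (excess), DABCO (cat.), MeOH, rt
Reagents that add atoms: none
Why: Morita–Baylis–Hillman reaction; the α-silyloxy aldehyde is an activated electrophile, and the new C7 carbinol centre needs no control because it becomes sp2 in step 14.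

Step 14
Reactants: 20 the Morita–Baylis–Hillman adduct
Product: 22 methyl (2Z,4R,5E,9Z)-2-(bromomethyl)-11-{[tert-butyl(dimethyl)silyl]oxy}-6-{[tert-butyl(diphenyl)silyl]oxymethyl}-10-iodo-4-(triethylsilyloxy)undeca-2,5,9-trienoate, via mesylate 21 (not isolated)
Conditions: Ms2O, iPr2NEt, CH2Cl2, −20 °C; then LiBr, THF, 0 °C → rt
Reagents that add atoms: lithium bromide, [Li+].[Br-]
Why: sulfonylation then SN2′ displacement by bromide moves the leaving group to C13 and should give the conjugated (Z)-allylic bromide (bromomethyl cis to C6, ester trans), the isomer normally obtained from acrylate-derived adducts of this kind.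

Step 15
Reactants: 22 the allylic bromide; 23 ethylene glycol
Product: 24 methyl (2E,4R,5E,9Z)-11-{[tert-butyl(dimethyl)silyl]oxy}-6-{[tert-butyl(diphenyl)silyl]oxymethyl}-2-[(2-hydroxyethoxy)methyl]-10-iodo-4-(triethylsilyloxy)undeca-2,5,9-trienoate
Conditions: 23 (excess), Ag2O, MeCN, rt, dark
Reagents that add atoms: none
Why: silver-assisted Williamson etherification (SN2 at the primary allylic bromide) with a large excess of the diol should give the monoether (C13–O–C8) with the alkene geometry unchanged; the neutral conditions avoid oxa-Michael addition and transesterification.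

Step 16
Reactants: 24 the hydroxyethyl ether
Product: 25 the corresponding 2-oxoethyl ether (C9 aldehyde)
Conditions: DMP, NaHCO3, CH2Cl2, 0 °C → rt
Reagents that add atoms: none
Why: Dess–Martin oxidation of the primary alcohol to the α-alkoxy aldehyde without touching the silyl ethers, the ester or the alkenyl iodide.

Step 17
Reactants: 25 the iodo aldehyde
Product: 26 methyl (3E,5R,6E,10Z)-11-{[tert-butyl(dimethyl)silyl]oxymethyl}-7-{[tert-butyl(diphenyl)silyl]oxymethyl}-12-hydroxy-5-(triethylsilyloxy)-1-oxacyclotrideca-3,6,10-triene-3-carboxylate (C9 carbinol, both epimers)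
Conditions: CrCl2 (excess), NiCl2 (cat.), DMSO–THF, rt, high dilution (slow addition)
Reagents that add atoms: none
Why: Nozaki–Hiyama–Kishi reaction: nickel-catalysed activation of the C10–I bond, transfer to trivalent chromium and addition to the C9 aldehyde closes the 13-membered ring end to end with retention of alkene geometry and tolerance of the ester; the C9 configuration is irrelevant.

Step 18
Reactants: 26 the macrocyclic allylic alcohol
Product: 27 methyl (3E,5R,6E,10Z)-11-{[tert-butyl(dimethyl)silyl]oxymethyl}-7-{[tert-butyl(diphenyl)silyl]oxymethyl}-12-oxo-5-(triethylsilyloxy)-1-oxacyclotrideca-3,6,10-triene-3-carboxylate (13-membered α-allyloxy enone: C9 ketone, C8–O–C13 ether)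
Conditions: DMP, NaHCO3, CH2Cl2, 0 °C → rt
Reagents that add atoms: none
Why: Dess–Martin oxidation of the allylic alcohol to the enone under neutral conditions, so the enone with the C9 carbonyl cis to C2 is not isomerised.

Step 19
Reactants: 27 the 13-membered α-allyloxy enone
Product: 30 methyl 2-[(1R,2R,3E,7Z,10R)-8-{[tert-butyl(dimethyl)silyl]oxymethyl}-4-{[tert-butyl(diphenyl)silyl]oxymethyl}-10-hydroxy-9-oxo-2-(triethylsilyloxy)cyclodeca-3,7-dien-1-yl]prop-2-enoate (ten-membered 8α-hydroxy-9-ketone with the C7 acrylate; 6R,7R,8R), via lithium enolate 28 (not isolated), via lithium alkoxide 29 (not isolated)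
Conditions: LiN(SiMe3)2 (1.05 equiv), THF, −78 → −40 °C; AcOH, −78 °C
Reagents that add atoms: none
Why: Proposed new method: LiN(SiMe3)2 removes an α′ proton at C8 (the kinetic site of the enone, lithium chelated by the ether oxygen) and the enolate carbon bonds to C7, the β-carbon of the acrylate, through a five-membered envelope while the allylic C13–O bond breaks, a [2,3]-sigmatropic shift that could equally run as Michael addition and alkoxide elimination; the closest known reactions are the [2,3]-Wittig ring contraction of 13-membered diallylic ethers to cyclodeca-1,5-dienes and the [2,3]-shift of acyclic α-allyloxy ketone enolates, which have not been combined in one substrate. The ten-membered carbocycle is closed by contraction of the 13-membered oxacycle (transannular C7–C8 bond formation with O and C13 leaving the ring), not by end-to-end cyclisation, and the exocyclic C11=C13 methylene is released in the same event. C7 is controlled by C6: allylic 1,3-strain against the C13 methylene holds H6 in the alkene plane and C8 adds anti to the C6–O bond on the face that carries C5, which gives the trans C6–O/C7–C11 relationship needed for the lactone. C8 is controlled by the envelope: with C5 above C6 the enolate arm (C9, C10) can only lie on the H7 side, where lithium can bridge the enolate oxygen and the ester carbonyl, so the hydroxyl is expected trans to the C7 acrylate (8α) and is inverted in step 20. The step needs the [2,3] mode over the [3,3] oxy-Claisen mode (C9–C7 bonding) and over γ-deprotonation at C2, which the electrophilic C7, the lithium counter-ion and the low temperature should secure, and the C12 ester must survive next to the new alkoxide 29, which the cold AcOH quench should secure.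

Step 20
Reactants: 30 the 8α-hydroxy ketone; 31 (S)-2-methylbutanoic acid
Product: 32 the 8β-[(2S)-2-methylbutanoyloxy]-9-ketone (6R,7R,8S; other groups as in 30)
Conditions: PPh3, DIAD, PhMe, 0 °C (betaine preformed); then 30 and 31, 0 °C → rt
Reagents that add atoms: none
Why: Mitsunobu esterification: the C8 alkoxyphosphonium ion is displaced by the carboxylate with inversion (SN2 assisted by the adjacent carbonyl), which turns the 8α-alcohol into the 8β-ester of the target without touching the stereocentre of the acid.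

Step 21
Reactants: 32 the α-acyloxy enone
Product: 33 the 9α-alcohol (6R,7R,8S,9S)
Conditions: NaBH4, CeCl3·7H2O, MeOH, −78 °C
Reagents that add atoms: none
Why: Luche reduction gives 1,2-reduction of the enone, and hydride is expected to add anti to the C8–O bond (polar Felkin–Anh model, attack from the ring periphery), giving the 9α-alcohol trans to the 8β-ester; the low temperature suppresses O8 to O9 acyl migration.

Step 22
Reactants: 33 the 9α-alcohol
Product: 34 the 9α-acetate (6R,7R,8S,9S)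
Conditions: Ac2O, pyridine, DMAP (cat.), CH2Cl2, 0 °C
Reagents that add atoms: acetic anhydride, CC(=O)OC(C)=O
Why: acylation of the secondary allylic alcohol with retention, carried out at once so that the neighbouring ester cannot migrate.

Step 23
Reactants: 34 the fully protected diester
Product: 36 9α-acetoxy-15-(TBDPS-oxy)-14-hydroxy-8β-[(2S)-2-methylbutanoyloxy]germacra-1(10),4,11(13)-trien-6α,12-olide (6R,7S,8S,9S), via dihydroxy ester 35 (not isolated)
Conditions: HF·pyridine, pyridine, THF, 0 °C → rt; then PPTS (cat.), PhH, 50 °C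
Reagents that add atoms: none
Why: fluoride cleaves the secondary TES and the primary TBS ether much faster than the TBDPS ether, and the freed C6 hydroxyl lactonises onto the C12 methyl ester under mild acid (5-exo-trig transesterification) to the trans-fused α-methylene-γ-butyrolactone with C6 and C7 unchanged.

Step 24
Reactants: 36 the lactone with free C14 alcohol
Product: 37 the C14 aldehyde (enal, C14 trans to C2), C15 still TBDPS-protected
Conditions: DMP, NaHCO3, CH2Cl2, 0 °C
Reagents that add atoms: none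
Why: Dess–Martin oxidation of the only free hydroxyl, a primary allylic alcohol, gives the enal without isomerising the ring alkene.

Step 25
Reactants: 37 the silyl-protected enal
Product: 38 CNP0247637.6
Conditions: HF·pyridine, THF, rt
Reagents that add atoms: none
Why: fluoride cleavage of the primary TBDPS ether under non-basic conditions that the enal, the α-methylene lactone and both esters should tolerate.

**Compound list**

1 | ethyl (triphenylphosphoranylidene)acetate | CCOC(=O)C=P(c1ccccc1)(c1ccccc1)c1ccccc1 | starting material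
2 | allyl bromide | C=CCBr | starting material
3 | (1-ethoxy-1-oxopent-4-en-2-yl)triphenylphosphonium bromide | CCOC(=O)C(CC=C)[P+](c1ccccc1)(c1ccccc1)c1ccccc1.[Br-] | intermediate
4 | ethyl 2-(triphenylphosphoranylidene)pent-4-enoate | CCOC(=O)C(CC=C)=P(c1ccccc1)(c1ccccc1)c1ccccc1 | intermediate
5 | (S)-2,2-dimethyl-1,3-dioxolane-4-carbaldehyde | O=C[C@@H]1COC(C)(C)O1 | starting material
6 | ethyl (2E)-2-{[(4R)-2,2-dimethyl-1,3-dioxolan-4-yl]methylidene}pent-4-enoate | CCOC(=O)/C(CC=C)=C/[C@@H]1COC(C)(C)O1 | intermediate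
7 | (2E)-2-{[(4R)-2,2-dimethyl-1,3-dioxolan-4-yl]methylidene}pent-4-en-1-ol | OC/C(CC=C)=C/[C@@H]1COC(C)(C)O1 | intermediate
8 | tert-butyl{[(2E)-2-{[(4R)-2,2-dimethyl-1,3-dioxolan-4-yl]methylidene}pent-4-en-1-yl]oxy}diphenylsilane | CC(C)(C)[Si](OC/C(CC=C)=C/[C@@H]1COC(C)(C)O1)(c1ccccc1)c1ccccc1 | intermediate
9 | (2R,3E)-4-{[tert-butyl(diphenyl)silyl]oxymethyl}hepta-3,6-diene-1,2-diol | CC(C)(C)[Si](OC/C(CC=C)=C/[C@@H](O)CO)(c1ccccc1)c1ccccc1 | intermediate
10 | (2R,3E)-4-{[tert-butyl(diphenyl)silyl]oxymethyl}-1,2-bis(triethylsilyloxy)hepta-3,6-diene | CC[Si](CC)(CC)OC[C@H](O[Si](CC)(CC)CC)/C=C(/CO[Si](c1ccccc1)(c1ccccc1)C(C)(C)C)CC=C | intermediate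
11 | 9-alkyl-9-borabicyclo[3.3.1]nonane from 10 (boron on C1) | CC[Si](CC)(CC)OC[C@H](O[Si](CC)(CC)CC)/C=C(/CO[Si](c1ccccc1)(c1ccccc1)C(C)(C)C)CCCB1C2CCCC1CCC2 | intermediate
12 | (4E,6R)-4-{[tert-butyl(diphenyl)silyl]oxymethyl}-6,7-bis(triethylsilyloxy)hept-4-en-1-ol | CC[Si](CC)(CC)OC[C@H](O[Si](CC)(CC)CC)/C=C(/CO[Si](c1ccccc1)(c1ccccc1)C(C)(C)C)CCCO | intermediate
13 | (4E,6R)-4-{[tert-butyl(diphenyl)silyl]oxymethyl}-6,7-bis(triethylsilyloxy)hept-4-enal | CC[Si](CC)(CC)OC[C@H](O[Si](CC)(CC)CC)/C=C(/CO[Si](c1ccccc1)(c1ccccc1)C(C)(C)C)CCC=O | intermediate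
14 | ethyl iodo(triphenylphosphoranylidene)acetate | CCOC(=O)C(I)=P(c1ccccc1)(c1ccccc1)c1ccccc1 | intermediate
15 | ethyl (2Z,6E,8R)-6-{[tert-butyl(diphenyl)silyl]oxymethyl}-2-iodo-8,9-bis(triethylsilyloxy)nona-2,6-dienoate | CC[Si](CC)(CC)OC[C@H](O[Si](CC)(CC)CC)/C=C(/CO[Si](c1ccccc1)(c1ccccc1)C(C)(C)C)CC/C=C(/C(=O)OCC)I | intermediate
16 | (2Z,6E,8R)-6-{[tert-butyl(diphenyl)silyl]oxymethyl}-2-iodo-8,9-bis(triethylsilyloxy)nona-2,6-dien-1-ol | CC[Si](CC)(CC)OC[C@H](O[Si](CC)(CC)CC)/C=C(/CO[Si](c1ccccc1)(c1ccccc1)C(C)(C)C)CC/C=C(/CO)I | intermediate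
17 | (2Z,6E,8R)-1-{[tert-butyl(dimethyl)silyl]oxy}-6-{[tert-butyl(diphenyl)silyl]oxymethyl}-2-iodo-8,9-bis(triethylsilyloxy)nona-2,6-diene | CC[Si](CC)(CC)OC[C@H](O[Si](CC)(CC)CC)/C=C(/CO[Si](c1ccccc1)(c1ccccc1)C(C)(C)C)CC/C=C(/CO[Si](C)(C)C(C)(C)C)I | intermediate
18 | (2R,3E,7Z)-9-{[tert-butyl(dimethyl)silyl]oxy}-4-{[tert-butyl(diphenyl)silyl]oxymethyl}-8-iodo-2-(triethylsilyloxy)nona-3,7-dienal | O=C[C@H](O[Si](CC)(CC)CC)/C=C(/CO[Si](c1ccccc1)(c1ccccc1)C(C)(C)C)CC/C=C(/CO[Si](C)(C)C(C)(C)C)I | intermediate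
19 | methyl acrylate | C=CC(=O)OC | starting material
20 | methyl (4R,5E,9Z)-11-{[tert-butyl(dimethyl)silyl]oxy}-6-{[tert-butyl(diphenyl)silyl]oxymethyl}-3-hydroxy-10-iodo-2-methylidene-4-(triethylsilyloxy)undeca-5,9-dienoate (C3 epimers) | C=C(C(=O)OC)C(O)[C@H](O[Si](CC)(CC)CC)/C=C(/CO[Si](c1ccccc1)(c1ccccc1)C(C)(C)C)CC/C=C(/CO[Si](C)(C)C(C)(C)C)I | intermediate
21 | 3-methanesulfonate of 20 (C3 epimers) | C=C(C(=O)OC)C(OS(C)(=O)=O)[C@H](O[Si](CC)(CC)CC)/C=C(/CO[Si](c1ccccc1)(c1ccccc1)C(C)(C)C)CC/C=C(/CO[Si](C)(C)C(C)(C)C)I | intermediate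
22 | methyl (2Z,4R,5E,9Z)-2-(bromomethyl)-11-{[tert-butyl(dimethyl)silyl]oxy}-6-{[tert-butyl(diphenyl)silyl]oxymethyl}-10-iodo-4-(triethylsilyloxy)undeca-2,5,9-trienoate | COC(=O)/C(CBr)=C/[C@H](O[Si](CC)(CC)CC)/C=C(/CO[Si](c1ccccc1)(c1ccccc1)C(C)(C)C)CC/C=C(/CO[Si](C)(C)C(C)(C)C)I | intermediate
23 | ethylene glycol | OCCO | starting material
24 | methyl (2E,4R,5E,9Z)-11-{[tert-butyl(dimethyl)silyl]oxy}-6-{[tert-butyl(diphenyl)silyl]oxymethyl}-2-[(2-hydroxyethoxy)methyl]-10-iodo-4-(triethylsilyloxy)undeca-2,5,9-trienoate | COC(=O)/C(COCCO)=C/[C@H](O[Si](CC)(CC)CC)/C=C(/CO[Si](c1ccccc1)(c1ccccc1)C(C)(C)C)CC/C=C(/CO[Si](C)(C)C(C)(C)C)I | intermediate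
25 | methyl (2E,4R,5E,9Z)-11-{[tert-butyl(dimethyl)silyl]oxy}-6-{[tert-butyl(diphenyl)silyl]oxymethyl}-10-iodo-2-[(2-oxoethoxy)methyl]-4-(triethylsilyloxy)undeca-2,5,9-trienoate | COC(=O)/C(COCC=O)=C/[C@H](O[Si](CC)(CC)CC)/C=C(/CO[Si](c1ccccc1)(c1ccccc1)C(C)(C)C)CC/C=C(/CO[Si](C)(C)C(C)(C)C)I | intermediate
26 | methyl (3E,5R,6E,10Z)-11-{[tert-butyl(dimethyl)silyl]oxymethyl}-7-{[tert-butyl(diphenyl)silyl]oxymethyl}-12-hydroxy-5-(triethylsilyloxy)-1-oxacyclotrideca-3,6,10-triene-3-carboxylate (C12 epimers) | COC(=O)/C1=C/[C@H](O[Si](CC)(CC)CC)/C=C(/CO[Si](c2ccccc2)(c2ccccc2)C(C)(C)C)CC/C=C(/CO[Si](C)(C)C(C)(C)C)C(O)COC1 | intermediate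
27 | methyl (3E,5R,6E,10Z)-11-{[tert-butyl(dimethyl)silyl]oxymethyl}-7-{[tert-butyl(diphenyl)silyl]oxymethyl}-12-oxo-5-(triethylsilyloxy)-1-oxacyclotrideca-3,6,10-triene-3-carboxylate | COC(=O)/C1=C/[C@H](O[Si](CC)(CC)CC)/C=C(/CO[Si](c2ccccc2)(c2ccccc2)C(C)(C)C)CC/C=C(/CO[Si](C)(C)C(C)(C)C)C(=O)COC1 | intermediate
28 | lithium (Z)-enolate of 27 (C8=C9, O–Li cis to the ring ether oxygen) | [Li+].COC(=O)/C1=C/[C@H](O[Si](CC)(CC)CC)/C=C(/CO[Si](c2ccccc2)(c2ccccc2)C(C)(C)C)CC/C=C(/CO[Si](C)(C)C(C)(C)C)\C([O-])=C\OC1 | intermediate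
29 | lithium 8α-alkoxide of 30 | [Li+].C=C(C(=O)OC)[C@H]1[C@H](O[Si](CC)(CC)CC)/C=C(/CO[Si](c2ccccc2)(c2ccccc2)C(C)(C)C)CC/C=C(/CO[Si](C)(C)C(C)(C)C)C(=O)[C@@H]1[O-] | intermediate
30 | methyl 2-[(1R,2R,3E,7Z,10R)-8-{[tert-butyl(dimethyl)silyl]oxymethyl}-4-{[tert-butyl(diphenyl)silyl]oxymethyl}-10-hydroxy-9-oxo-2-(triethylsilyloxy)cyclodeca-3,7-dien-1-yl]prop-2-enoate (6R,7R,8R; 8α-OH) | C=C(C(=O)OC)[C@H]1[C@H](O[Si](CC)(CC)CC)/C=C(/CO[Si](c2ccccc2)(c2ccccc2)C(C)(C)C)CC/C=C(/CO[Si](C)(C)C(C)(C)C)C(=O)[C@@H]1O | intermediate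
31 | (S)-2-methylbutanoic acid | CC[C@H](C)C(=O)O | starting material
32 | 8β-[(2S)-2-methylbutanoyloxy]-9-ketone: C8 ester of the C8 epimer of 30 (6R,7R,8S) | C=C(C(=O)OC)[C@H]1[C@H](O[Si](CC)(CC)CC)/C=C(/CO[Si](c2ccccc2)(c2ccccc2)C(C)(C)C)CC/C=C(/CO[Si](C)(C)C(C)(C)C)C(=O)[C@H]1OC(=O)[C@@H](C)CC | intermediate
33 | 9α-alcohol from 32 (6R,7R,8S,9S) | C=C(C(=O)OC)[C@H]1[C@H](O[Si](CC)(CC)CC)/C=C(/CO[Si](c2ccccc2)(c2ccccc2)C(C)(C)C)CC/C=C(/CO[Si](C)(C)C(C)(C)C)[C@H](O)[C@H]1OC(=O)[C@@H](C)CC | intermediate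
34 | 9α-acetate of 33 (6R,7R,8S,9S) | C=C(C(=O)OC)[C@H]1[C@H](O[Si](CC)(CC)CC)/C=C(/CO[Si](c2ccccc2)(c2ccccc2)C(C)(C)C)CC/C=C(/CO[Si](C)(C)C(C)(C)C)[C@H](OC(C)=O)[C@H]1OC(=O)[C@@H](C)CC | intermediate
35 | 6α,14-dihydroxy methyl ester from 34 (TES and TBS removed; 6R,7S,8S,9S) | C=C(C(=O)OC)[C@H]1[C@H](O)/C=C(/CO[Si](c2ccccc2)(c2ccccc2)C(C)(C)C)CC/C=C(/CO)[C@H](OC(C)=O)[C@H]1OC(=O)[C@@H](C)CC | intermediate
36 | 9α-acetoxy-15-[tert-butyl(diphenyl)silyl]oxy-14-hydroxy-8β-[(2S)-2-methylbutanoyloxy]germacra-1(10),4,11(13)-trien-6α,12-olide (6R,7S,8S,9S) | C=C1C(=O)O[C@@H]2/C=C(/CO[Si](c3ccccc3)(c3ccccc3)C(C)(C)C)CC/C=C(/CO)[C@H](OC(C)=O)[C@@H](OC(=O)[C@@H](C)CC)[C@@H]12 | intermediate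
37 | 9α-acetoxy-15-[tert-butyl(diphenyl)silyl]oxy-8β-[(2S)-2-methylbutanoyloxy]-14-oxogermacra-1(10),4,11(13)-trien-6α,12-olide (6R,7S,8S,9S) | C=C1C(=O)O[C@@H]2/C=C(/CO[Si](c3ccccc3)(c3ccccc3)C(C)(C)C)CC/C=C(/C=O)[C@H](OC(C)=O)[C@@H](OC(=O)[C@@H](C)CC)[C@@H]12 | intermediate
38 | CNP0247637.6: 9α-acetoxy-15-hydroxy-8β-[(2S)-2-methylbutanoyloxy]-14-oxogermacra-1(10),4,11(13)-trien-6α,12-olide (6R,7S,8S,9S; C14 trans to C2, C15 trans to C6) | C=C1C(=O)O[C@@H]2/C=C(/CO)CC/C=C(/C=O)[C@H](OC(C)=O)[C@@H](OC(=O)[C@@H](C)CC)[C@@H]12 | target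

**Step count and risks**

Total step count: 25. Longest linear sequence: 25 steps (from 1 and 2; all other inputs are commercial).

Steps most likely to fail:

Step 19 (Proposed new method). What may go wrong: the enolate may react through the [3,3] mode or not at all, enolisation may occur at C2, or the C8 alkoxide may attack the C12 ester before the quench. Fallback with known chemistry, setting out from 22 and coming back at 32: the C7–C8 bond is made first and the ten-membered ring is closed afterwards. Indium-mediated Barbier allylation of (4-methoxybenzyloxy)acetaldehyde with 22 (indium powder (In), THF–H2O, rt; γ-attack of the 2-(methoxycarbonyl)allyl indium species, normally syn-selective) should give the acyclic 8β-hydroxy α-methylene ester F1. Esterification with 31 (DCC, DMAP, CH2Cl2, 0 °C) gives the C8 2-methylbutanoate F2. DDQ (CH2Cl2, pH 7 buffer) removes the 4-methoxybenzyl group to give the C9 primary alcohol F3, and DMP oxidation gives the C9 aldehyde F4. Nozaki–Hiyama–Kishi closure (CrCl2, NiCl2 cat., DMSO, high dilution) between C9 and the C10 iodide forms the ten-membered C9 carbinol F5 as a pair of C9 epimers, and DMP oxidation gives 32.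

Step 20. What may go wrong: slow activation of the hindered α-ketol, elimination toward C7, or acylation with retention. Fallback, setting out from 30 and coming back at 32: the alcohol is isolated as a far more reactive sulfonate and displaced by a naked carboxylate. Tf2O and 2,6-lutidine (CH2Cl2, −78 °C) give the α-keto triflate F6, which the caesium salt of 31 (Cs2CO3, 18-crown-6, PhMe, −20 °C) should displace with inversion to give 32.

Step 21. What may go wrong: hydride delivery to the other face of the C9 carbonyl in the flexible ten-membered ring, or O8 to O9 acyl migration. Fallback, setting out from 32 and coming back at 34: if reduction gives mainly the 9β-alcohol F7, this epimer is used. Mitsunobu reaction with AcOH (PPh3, DIAD, PhMe, 0 °C) inverts C9 and installs the acetate in one operation to give 34; the cis relationship of the C8 ester and the C9 leaving group should prevent anchimeric participation.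

**Further compounds**

F1 | step 19 | methyl (6R,7R,8S)-configured acyclic 8β-hydroxy ester: C7 acrylate, C8–OH, C9H2–O-(4-methoxybenzyl), 6α-OTES, C10 iodide, C14 OTBS, C15 OTBDPS | C=C(C(=O)OC)[C@H]([C@H](O)COCc1ccc(OC)cc1)[C@H](O[Si](CC)(CC)CC)/C=C(/CO[Si](c1ccccc1)(c1ccccc1)C(C)(C)C)CC/C=C(/CO[Si](C)(C)C(C)(C)C)I
F2 | step 19 | C8 (2S)-2-methylbutanoate of F1 | C=C(C(=O)OC)[C@H]([C@H](OC(=O)[C@@H](C)CC)COCc1ccc(OC)cc1)[C@H](O[Si](CC)(CC)CC)/C=C(/CO[Si](c1ccccc1)(c1ccccc1)C(C)(C)C)CC/C=C(/CO[Si](C)(C)C(C)(C)C)I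
F3 | step 19 | C9 primary alcohol from F2 | C=C(C(=O)OC)[C@H]([C@H](OC(=O)[C@@H](C)CC)CO)[C@H](O[Si](CC)(CC)CC)/C=C(/CO[Si](c1ccccc1)(c1ccccc1)C(C)(C)C)CC/C=C(/CO[Si](C)(C)C(C)(C)C)I
F4 | step 19 | C9 aldehyde from F3 | C=C(C(=O)OC)[C@H]([C@H](OC(=O)[C@@H](C)CC)C=O)[C@H](O[Si](CC)(CC)CC)/C=C(/CO[Si](c1ccccc1)(c1ccccc1)C(C)(C)C)CC/C=C(/CO[Si](C)(C)C(C)(C)C)I
F5 | step 19 | ten-membered C9 carbinol (C9 epimers) with 8β-(2S)-2-methylbutanoate | C=C(C(=O)OC)[C@H]1[C@H](O[Si](CC)(CC)CC)/C=C(/CO[Si](c2ccccc2)(c2ccccc2)C(C)(C)C)CC/C=C(/CO[Si](C)(C)C(C)(C)C)C(O)[C@H]1OC(=O)[C@@H](C)CC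
F6 | step 20 | 8α-trifluoromethanesulfonate of 30 | C=C(C(=O)OC)[C@H]1[C@H](O[Si](CC)(CC)CC)/C=C(/CO[Si](c2ccccc2)(c2ccccc2)C(C)(C)C)CC/C=C(/CO[Si](C)(C)C(C)(C)C)C(=O)[C@@H]1OS(=O)(=O)C(F)(F)F
F7 | step 21 | 9β-alcohol, C9 epimer of 33 (6R,7R,8S,9R) | C=C(C(=O)OC)[C@H]1[C@H](O[Si](CC)(CC)CC)/C=C(/CO[Si](c2ccccc2)(c2ccccc2)C(C)(C)C)CC/C=C(/CO[Si](C)(C)C(C)(C)C)[C@@H](O)[C@H]1OC(=O)[C@@H](C)CC
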